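The dihydropyran ring (O1, C2-Me, C3-CH2OH, C4-CH2CO2R, C5-CO2Me, C6) is cut at C3–C4. The segment C6=C5(CO2Me)–C4–CH2–CO2 is the intact carbon chain of methyl coumalate, which the alkoxide of (R)-1-(oxiran-2-yl)ethanol opens at C6, leaving the two carboxyl groups differentiated. In the key step Ti(III) opens the epoxide to a C3 radical that closes the ring 6-exo onto the acrylate carbon C4. One operation forms the ring, releases the CH2OH group and sets C3 and C4 from C2, the only purchased stereocentre. Its precursor is an acyclic (2E,4E)-alkoxymethylene glutaconate diester that already carries the protected hydroxytyrosol.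

Key step: step 6

Remark on numbering: the pyran numbering of the target (O1, C2, C3, C4, C5, C6) is used for the same atoms in all intermediates.
Assumption: the oxirane carbon that becomes C3 is carried as a mixture of both epimers. It turns into a planar radical in step 6, so the SMILES of 5 and 7–10 leave this one centre undefined.

Step 1
Reactants: 1 hydroxytyrosol
Product: 2 2-[3,4-bis(benzyloxy)phenyl]ethan-1-ol
Conditions: BnBr (2.1 equiv), K2CO3, acetone, reflux
Reagents that add atoms: benzyl bromide, BrCc1ccccc1
Why: Williamson ether synthesis, in which K2CO3 deprotonates only the two phenols, so the aliphatic alcohol stays free.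

Step 2
Reactants: 2 2-[3,4-bis(benzyloxy)phenyl]ethan-1-ol
Product: 3 1,2-bis(benzyloxy)-4-(2-iodoethyl)benzene
Conditions: I2, PPh3, imidazole, CH2Cl2, 0 °C to rt
Reagents that add atoms: iodine, II
Why: Appel-type iodination (Garegg–Samuelsson conditions) replaces the primary hydroxyl by SN2 under near-neutral conditions that leave the benzyl ethers untouched.

Step 3
Reactants: 4 (R)-but-3-en-2-ol
Product: 5 (1R)-1-(oxiran-2-yl)ethan-1-ol (both oxirane epimers)
Conditions: mCPBA, CH2Cl2, 0 °C to rt; KF, filter; distil
Reagents that add atoms: mCPBA (3-chloroperoxybenzoic acid), OOC(=O)c1cccc(Cl)c1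
Why: Hydroxyl-assisted Prilezhaev epoxidation of the terminal alkene leaves the carbinol centre (future C2, R) untouched, and the new oxirane centre needs no control because step 6 erases it.

Step 4
Reactants: 5 (1R)-1-(oxiran-2-yl)ethan-1-ol; 6 methyl coumalate (methyl 2-oxo-2H-pyran-5-carboxylate); 3 1,2-bis(benzyloxy)-4-(2-iodoethyl)benzene
Product: 9 2-[3,4-bis(benzyloxy)phenyl]ethyl (2Z,4E)-4-(methoxycarbonyl)-5-[(1R)-1-(oxiran-2-yl)ethoxy]penta-2,4-dienoate, via potassium (1R)-1-(oxiran-2-yl)ethanolate 7 (not isolated), via potassium (2Z,4E)-dienoate salt 8 (not isolated)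
Conditions: 5, KHMDS (0.98 equiv), THF, −78 °C; add to 6 (1.05 equiv), THF, −78 to 0 °C; then 3 (1.1 equiv), DMF, rt
Reagents that add atoms: none
Why: 1,6-Conjugate addition with ring opening of a 2-pyranone, followed by SN2 alkylation of the carboxylate: C6 is the common terminus of both acceptor systems of 6 and the site where amines, hydride, enolates and even Grignard reagents are known to enter, loss of the lactone carboxylate from the adduct is irreversible and should give the (2Z,4E)-dienoate with OR cis to C4, the cold aprotic medium suppresses Payne migration, the C2–O bond is never broken (R retained), and alkylation in the same flask avoids the free Z-acid, which could close back to 6.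

Step 5
Reactants: 9 (2Z,4E)-diester
Product: 10 2-[3,4-bis(benzyloxy)phenyl]ethyl (2E,4E)-4-(methoxycarbonyl)-5-[(1R)-1-(oxiran-2-yl)ethoxy]penta-2,4-dienoate
Conditions: PhSSPh (10 mol %), 390 nm LED, CH2Cl2, rt
Reagents that add atoms: none
Why: Thiyl-radical-catalysed Z to E isomerisation (reversible addition and loss of PhS•) should drain the 2Z-enoate, strained by the contact of its ester with the C5 substituents, into the thermodynamic (2E,4E)-diene, while the epoxide and C2 are inert to these neutral conditions.

Step 6
Reactants: 10 (2E,4E)-diester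
Product: 11 methyl (2R,3R,4S)-4-(2-{2-[3,4-bis(benzyloxy)phenyl]ethoxy}-2-oxoethyl)-3-(hydroxymethyl)-2-methyl-3,4-dihydro-2H-pyran-5-carboxylate
Conditions: Cp2TiCl2 (20 mol %), Mn dust, 2,4,6-collidine·HCl (2.5 equiv), THF (high dilution), rt, slow addition of 10
Reagents that add atoms: none
Why: Cp2TiCl (from Cp2TiCl2 and Mn) binds the oxirane oxygen and cleaves the C3–O bond homolytically, so that titanium ends on the primary oxygen and both oxirane epimers give the same planar, nucleophilic secondary radical at C3; this radical adds to C4, the β-carbon of the (E)-acrylate, the resulting α-ester radical is reduced by a second Ti(III) to a titanium enolate, and collidinium chloride protonates the enolate and the Ti–O bond, which frees CH2CO2R and CH2OH and returns Ti(IV) to the Mn cycle. The closest known reaction type is the titanocene(III)-mediated reductive epoxide–olefin cyclisation (Nugent–RajanBabu reaction) in its catalytic Mn/collidine hydrochloride form, for which acrylates are the standard acceptors. The dihydropyran closes in 6-exo-trig mode through a half-chair in which O1, C6, C5 and C4 stay coplanar, while 7-endo attack at the α-carbon is disfavoured by polarity and 5-endo attack at C5 by geometry. C3: with the C2 methyl pseudo-equatorial and anti to the forming bond, the bulky CH2OTi arm should take the position next to C2–H rather than next to C2–O1 (allylic-strain control within the chair-like model for exo radical closure), which gives the 2,3-trans relation. C4: the (E)-acrylate arm should lie pseudo-equatorial, where it keeps residual overlap with C5=C6 and avoids the syn-axial H at C2, which gives 3,4-trans and 2,4-cis, that is (2R,3R,4S). The step needs ring closure to outrun capture of the C3 radical by Ti(III) and the new alcohol not to lactonise onto the neighbouring ester: the cis-locked O1–C6=C5 tether and the activated acceptor speed the closure, slow addition at low titanium loading keeps Ti(III) scarce, and the buffered proton source removes the Lewis acidic titanium alkoxide at once.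

Step 7
Reactants: 11 dibenzyl-protected dihydropyran
Product: 12 methyl (2R,3R,4S)-4-{2-[2-(3,4-dihydroxyphenyl)ethoxy]-2-oxoethyl}-3-(hydroxymethyl)-2-methyl-3,4-dihydro-2H-pyran-5-carboxylate (CNP0204147.1)
Conditions: H2 (1 atm), 10% Pd/C, EtOAc, rt
Reagents that add atoms: none
Why: Catalytic hydrogenolysis of the two aryl benzyl ethers is neutral, so neither δ-lactonisation nor transesterification is triggered, and the push–pull C5=C6 double bond (a vinylogous carbonate) resists hydrogenation at 1 atm.

Compound list
1 | hydroxytyrosol | OCCc1ccc(O)c(O)c1 | starting material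
2 | 2-[3,4-bis(benzyloxy)phenyl]ethan-1-ol | OCCc1ccc(OCc2ccccc2)c(OCc2ccccc2)c1 | intermediate
3 | 1,2-bis(benzyloxy)-4-(2-iodoethyl)benzene | ICCc1ccc(OCc2ccccc2)c(OCc2ccccc2)c1 | intermediate
4 | (R)-but-3-en-2-ol | C[C@@H](O)C=C | starting material
5 | (1R)-1-(oxiran-2-yl)ethan-1-ol, both oxirane epimers | C[C@@H](O)C1CO1 | intermediate
6 | methyl coumalate | COC(=O)C1=COC(=O)C=C1 | starting material
7 | potassium (1R)-1-(oxiran-2-yl)ethanolate | C[C@@H]([O-])C1CO1.[K+] | intermediate (not isolated)
8 | potassium (2Z,4E)-4-(methoxycarbonyl)-5-[(1R)-1-(oxiran-2-yl)ethoxy]penta-2,4-dienoate | COC(=O)C(/C=C\C(=O)[O-])=C/O[C@H](C)C1CO1.[K+] | intermediate (not isolated)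
9 | 2-[3,4-bis(benzyloxy)phenyl]ethyl (2Z,4E)-4-(methoxycarbonyl)-5-[(1R)-1-(oxiran-2-yl)ethoxy]penta-2,4-dienoate | COC(=O)C(/C=C\C(=O)OCCc1ccc(OCc2ccccc2)c(OCc2ccccc2)c1)=C/O[C@H](C)C1CO1 | intermediate
10 | 2-[3,4-bis(benzyloxy)phenyl]ethyl (2E,4E)-4-(methoxycarbonyl)-5-[(1R)-1-(oxiran-2-yl)ethoxy]penta-2,4-dienoate | COC(=O)C(/C=C/C(=O)OCCc1ccc(OCc2ccccc2)c(OCc2ccccc2)c1)=C/O[C@H](C)C1CO1 | intermediate
11 | methyl (2R,3R,4S)-4-(2-{2-[3,4-bis(benzyloxy)phenyl]ethoxy}-2-oxoethyl)-3-(hydroxymethyl)-2-methyl-3,4-dihydro-2H-pyran-5-carboxylate | COC(=O)C1=CO[C@H](C)[C@@H](CO)[C@@H]1CC(=O)OCCc1ccc(OCc2ccccc2)c(OCc2ccccc2)c1 | intermediate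
12 | methyl (2R,3R,4S)-4-{2-[2-(3,4-dihydroxyphenyl)ethoxy]-2-oxoethyl}-3-(hydroxymethyl)-2-methyl-3,4-dihydro-2H-pyran-5-carboxylate | COC(=O)C1=CO[C@H](C)[C@@H](CO)[C@@H]1CC(=O)OCCc1ccc(O)c(O)c1 | target

Total step count: 7.
Longest linear sequence: 6 steps (1 → 2 → 3 → 9 → 10 → 11 → 12). The branch from 4 joins in step 4.

Steps most likely to fail

Step 6. The attack on the planar C3 radical may show poor facial selectivity, so that the CH2OH arm ends cis to its neighbours. The radical may also be captured by Ti(III) before the ring closes. The fallback replaces kinetic control at C3 by thermodynamic control. It sets out from 11 as obtained (mixed with its C3 epimer) and comes back at 11. Dess–Martin periodinane in CH2Cl2 would oxidise the primary alcohol to the 3-formyl dihydropyran F1. C3 is then enolisable, and short exposure to a weak base (Et3N, CH2Cl2, 0 °C) should drain the C3 epimer into the isomer whose formyl group is trans to both neighbours. The contact is kept brief so that retro-oxa-Michael opening at C2 does not set in. NaBH4 in MeOH at −20 °C would then reduce only the aldehyde and return 11.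

Step 4. The hard alkoxide may attack the lactone carbonyl instead of C6, or the epoxy alkoxide may undergo Payne migration. The fallback reverses the order of union and turns acyl attack to advantage. It sets out from 2, 6 and 5 and comes back at 10. The sodium alkoxide of 2 (NaH, THF, −78 °C) would open 6 at the acyl carbon. Bond rotation within the delocalised enolate should give the 2E-configured hydroxymethylene glutaconate mixed diester F2. Trapping with TsCl would give the enol tosylate F3. Addition–elimination at C6 with 5 (NaH, THF, −40 °C) would install the chiral alkoxy group with its C–O bond intact. This gives 10 directly, so step 5 is not needed.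

Step 5. The Z to E equilibration may stay incomplete, or the enol ether geometry may erode under irradiation. The fallback builds the E-acrylate by cross-coupling instead of isomerisation. It sets out from 5 and 2 and comes back at 10. Amine-catalysed oxa-Michael addition of 5 to methyl propiolate (N-methylmorpholine, CH2Cl2) would give the (E)-β-alkoxyacrylate F4. Iodination and elimination (NIS, CH2Cl2, then Et3N) would give the (Z)-α-iodo-β-alkoxyacrylate F5, with iodine cis to the alkoxy group. Acylation of 2 with acryloyl chloride and Et3N would give the hydroxytyrosyl acrylate F6. A Heck reaction of F5 with F6 (Pd(OAc)2, Ag2CO3, MeCN, 60 °C) forms the C4–C5 bond with E geometry and retention at C5=C6, which gives 10.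

Further compounds
F1 | step 6 | methyl (2R,3S,4S)-4-(2-{2-[3,4-bis(benzyloxy)phenyl]ethoxy}-2-oxoethyl)-3-formyl-2-methyl-3,4-dihydro-2H-pyran-5-carboxylate | COC(=O)C1=CO[C@H](C)[C@@H](C=O)[C@@H]1CC(=O)OCCc1ccc(OCc2ccccc2)c(OCc2ccccc2)c1
F2 | step 4 | 1-{2-[3,4-bis(benzyloxy)phenyl]ethyl} 5-methyl (2E)-4-(hydroxymethylidene)pent-2-enedioate | COC(=O)C(=CO)/C=C/C(=O)OCCc1ccc(OCc2ccccc2)c(OCc2ccccc2)c1
F3 | step 4 | 1-{2-[3,4-bis(benzyloxy)phenyl]ethyl} 5-methyl (2E,4E)-4-{[(4-methylbenzenesulfonyl)oxy]methylidene}pent-2-enedioate | COC(=O)C(/C=C/C(=O)OCCc1ccc(OCc2ccccc2)c(OCc2ccccc2)c1)=C/OS(=O)(=O)c1ccc(C)cc1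
F4 | step 5 | methyl (E)-3-[(1R)-1-(oxiran-2-yl)ethoxy]prop-2-enoate | COC(=O)/C=C/O[C@H](C)C1CO1
F5 | step 5 | methyl (Z)-2-iodo-3-[(1R)-1-(oxiran-2-yl)ethoxy]prop-2-enoate | COC(=O)C(/I)=C/O[C@H](C)C1CO1
F6 | step 5 | 2-[3,4-bis(benzyloxy)phenyl]ethyl prop-2-enoate | C=CC(=O)OCCc1ccc(OCc2ccccc2)c(OCc2ccccc2)c1
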